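**Retrosynthetic overview**
- The side chain is cut at the bond between the ketone carbon (C3 of the tridecanone chain) and C4. This gives an O-silylated N-acetyl-L-serine Weinreb amide, which carries the only stereocentre from the chiral pool, and a 10-(furyl)decyl Grignard reagent made from a terminal alkene by hydroboration and bromination.
- The propyl-bearing α-carbon of the furan comes from 1,2-addition of a propyl organometallic to a 5-(dec-9-enyl)-3,4-dimethylbutenolide, followed by aromatising loss of water.
- The plan rests on the two adjacent methyl-bearing ring carbons, furan C3 and C4. The bond between them is made as a C=C bond by intramolecular Horner–Wadsworth–Emmons olefination of the 2-(diethoxyphosphoryl)propanoate ester of an α-hydroxy methyl ketone, so each methyl arrives with its own fragment.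
- The α-hydroxy methyl ketone comes from undec-10-enal and 1-ethoxyvinyllithium (acetyl anion equivalent).
- Ring order: the single ring is closed as the butenolide (step 3) and aromatised to the furan (step 4).

Key step: step 3

Remark on the chemistry: the carbinol centre of the hydroxy ketone, ester and butenolide is carried racemic because aromatisation removes it. N-acetyl-L-serine is used as its commercial methyl ester so that the Weinreb amide is made without carboxyl activation, which would risk azlactone racemisation.

**Step 1**
Reactants: 1 undec-10-enal; 2 ethyl vinyl ether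
Product: 5 racemic 3-hydroxytridec-12-en-2-one, via 1-ethoxyvinyllithium 3 (not isolated), via 2-ethoxytrideca-1,12-dien-3-ol 4 (not isolated)
Conditions: 2, t-BuLi, THF, −78 → 0 °C; then 1, −78 °C; then 1 M HCl (aq.), 0 °C → rt
Reagents that add atoms: water, O
Why: α-Lithiation of the enol ether gives an acetyl anion equivalent that adds 1,2 to the aldehyde, and mild acid hydrolysis of the enol ether should unmask the methyl ketone without touching the terminal alkene; the new carbinol centre is formed racemic and is not needed.

**Step 2**
Reactants: 5 racemic 3-hydroxytridec-12-en-2-one; 6 2-(diethoxyphosphoryl)propanoic acid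
Product: 7 2-oxotridec-12-en-3-yl 2-(diethoxyphosphoryl)propanoate (mixture of stereoisomers)
Conditions: DCC, DMAP (cat.), CH2Cl2, 0 °C → rt
Reagents that add atoms: none
Why: Steglich esterification acylates the secondary α-ketol under near-neutral conditions, which should avoid ketol isomerisation and premature olefination.

**Step 3**
Reactants: 7 2-oxotridec-12-en-3-yl 2-(diethoxyphosphoryl)propanoate
Product: 8 racemic 5-(dec-9-en-1-yl)-3,4-dimethylfuran-2(5H)-one
Conditions: LiCl, DBU, MeCN, 0 °C → rt
Reagents that add atoms: none
Why: Lithium coordination to the phosphoryl and ester oxygens acidifies the phosphonate C–H so that DBU deprotonates it, and the stabilised carbanion attacks the neighbouring methyl ketone carbonyl to form the C3–C4 bond; the resulting oxaphosphetane collapses with loss of diethyl phosphate to the endocyclic tetrasubstituted alkene. The closest known reaction type is the Masamune–Roush variant of the intramolecular Horner–Wadsworth–Emmons butenolide synthesis from α-(phosphonoacyloxy) ketones. The five-membered lactone ring is closed in a 5-exo-trig mode, the ketone C=O lying outside the forming ring. No stereocentre is created, and the existing C5 centre is left racemic because step 4 removes it. The step needs chemoselective deprotonation at the doubly activated phosphonate carbon rather than at the ketone α-positions, which the large acidity difference and the weak amine base secure, so acyl migration and elimination of the acyloxy group should not compete. The alkene geometry is fixed by the ring, and the positions of both methyl groups are fixed beforehand by the propanoate and the methyl ketone.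

**Step 4**
Reactants: 8 racemic 5-(dec-9-en-1-yl)-3,4-dimethylfuran-2(5H)-one
Product: 10 2-(dec-9-en-1-yl)-3,4-dimethyl-5-propylfuran, via lactol 5-(dec-9-en-1-yl)-3,4-dimethyl-2-propyl-2,5-dihydrofuran-2-ol 9 (not isolated)
Conditions: n-PrMgCl, anhydrous CeCl3, THF, −78 °C; then 1 M HCl (aq.), 0 °C
Reagents that add atoms: n-propylmagnesium chloride, CCC[Mg]Cl
Why: The weakly basic organocerium reagent (Imamoto conditions) should add 1,2 to the lactone carbonyl rather than deprotonate C5, and the resulting lactol loses water on brief acid treatment in an aromatising dehydration that erases the C5 stereocentre.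

**Step 5**
Reactants: 10 2-(dec-9-en-1-yl)-3,4-dimethyl-5-propylfuran
Product: 12 10-(3,4-dimethyl-5-propylfuran-2-yl)decan-1-ol, via B-alkylborane 9-[10-(3,4-dimethyl-5-propylfuran-2-yl)decyl]-9-borabicyclo[3.3.1]nonane 11 (not isolated)
Conditions: 9-BBN, THF, 0 °C → rt; then NaOH (aq.), H2O2, 0 °C
Reagents that add atoms: hydrogen peroxide, OO
Why: Anti-Markovnikov hydroboration with the bulky 9-BBN is selective for the terminal alkene over the fully substituted furan, and cold alkaline peroxide oxidation of the C–B bond should leave the furan intact.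

**Step 6**
Reactants: 12 10-(3,4-dimethyl-5-propylfuran-2-yl)decan-1-ol
Product: 13 2-(10-bromodecyl)-3,4-dimethyl-5-propylfuran
Conditions: CBr4, PPh3, CH2Cl2, 0 °C
Reagents that add atoms: carbon tetrabromide, BrC(Br)(Br)Br
Why: The Appel reaction converts the primary alcohol into the bromide by SN2 displacement of an alkoxyphosphonium under neutral conditions, which the acid-sensitive tetraalkylfuran (no free ring position) should tolerate.

**Step 7**
Reactants: 14 methyl (2S)-2-acetamido-3-hydroxypropanoate (N-acetyl-L-serine methyl ester)
Product: 15 methyl (2S)-2-acetamido-3-[(tert-butyldimethylsilyl)oxy]propanoate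
Conditions: TBSCl, imidazole, DMF, 0 °C → rt
Reagents that add atoms: tert-butyldimethylsilyl chloride, CC(C)(C)[Si](C)(C)Cl
Why: Imidazole-promoted silylation protects the primary hydroxyl selectively over the amide N–H and does not touch the stereocentre.

**Step 8**
Reactants: 15 methyl (2S)-2-acetamido-3-[(tert-butyldimethylsilyl)oxy]propanoate
Product: 16 (2S)-2-acetamido-3-[(tert-butyldimethylsilyl)oxy]-N-methoxy-N-methylpropanamide
Conditions: MeNH(OMe)·HCl, i-PrMgCl, THF, −20 → 0 °C
Reagents that add atoms: N,O-dimethylhydroxylamine hydrochloride, CNOC.Cl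
Why: Direct aminolysis of the methyl ester by the chloromagnesium amide of N,O-dimethylhydroxylamine gives the Weinreb amide without carboxyl activation, and the acetamide N–H is deprotonated first, which shields the α-proton so the S configuration should be retained.

**Step 9**
Reactants: 13 2-(10-bromodecyl)-3,4-dimethyl-5-propylfuran; 16 (2S)-2-acetamido-3-[(tert-butyldimethylsilyl)oxy]-N-methoxy-N-methylpropanamide
Product: 18 N-[(2S)-1-[(tert-butyldimethylsilyl)oxy]-13-(3,4-dimethyl-5-propylfuran-2-yl)-3-oxotridecan-2-yl]acetamide, via [10-(3,4-dimethyl-5-propylfuran-2-yl)decyl]magnesium bromide 17 (not isolated)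
Conditions: 13, Mg turnings, THF, rt → 40 °C; 16 pretreated with i-PrMgCl (1 equiv), THF, −15 °C; then combine, 0 °C → rt; NH4Cl (aq.)
Reagents that add atoms: none
Why: In this Weinreb ketone synthesis the primary alkyl Grignard adds once to give a stable magnesium chelate that releases the ketone only on work-up, while prior deprotonation of the amide N–H prevents both quenching of the reagent and enolisation, so the serine-derived S centre is carried through unchanged.

**Step 10**
Reactants: 18 N-[(2S)-1-[(tert-butyldimethylsilyl)oxy]-13-(3,4-dimethyl-5-propylfuran-2-yl)-3-oxotridecan-2-yl]acetamide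
Product: 19 N-[(2S)-13-(3,4-dimethyl-5-propylfuran-2-yl)-1-hydroxy-3-oxotridecan-2-yl]acetamide (target)
Conditions: HF·pyridine, pyridine, THF, 0 °C → rt
Reagents that add atoms: none
Why: Pyridine-buffered fluoride cleavage of the primary silyl ether is neither basic enough to epimerise or eliminate the α-acetamido-β-hydroxy ketone nor acidic enough to open the furan.

**Compound list**
1 | undec-10-enal | C=CCCCCCCCCC=O | starting material
2 | ethyl vinyl ether | C=COCC | starting material
3 | 1-ethoxyvinyllithium | [Li]C(=C)OCC | intermediate
4 | racemic 2-ethoxytrideca-1,12-dien-3-ol | C=CCCCCCCCCC(O)C(=C)OCC | intermediate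
5 | racemic 3-hydroxytridec-12-en-2-one | C=CCCCCCCCCC(O)C(C)=O | intermediate
6 | 2-(diethoxyphosphoryl)propanoic acid (racemic) | CC(C(=O)O)P(=O)(OCC)OCC | starting material
7 | 2-oxotridec-12-en-3-yl 2-(diethoxyphosphoryl)propanoate (mixture of stereoisomers) | C=CCCCCCCCCC(OC(=O)C(C)P(=O)(OCC)OCC)C(C)=O | intermediate
8 | racemic 5-(dec-9-en-1-yl)-3,4-dimethylfuran-2(5H)-one | C=CCCCCCCCCC1OC(=O)C(C)=C1C | intermediate
9 | 5-(dec-9-en-1-yl)-3,4-dimethyl-2-propyl-2,5-dihydrofuran-2-ol (mixture of stereoisomers) | C=CCCCCCCCCC1OC(O)(CCC)C(C)=C1C | intermediate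
10 | 2-(dec-9-en-1-yl)-3,4-dimethyl-5-propylfuran | C=CCCCCCCCCc1oc(CCC)c(C)c1C | intermediate
11 | 9-[10-(3,4-dimethyl-5-propylfuran-2-yl)decyl]-9-borabicyclo[3.3.1]nonane | CCCc1oc(CCCCCCCCCCB2C3CCCC2CCC3)c(C)c1C | intermediate
12 | 10-(3,4-dimethyl-5-propylfuran-2-yl)decan-1-ol | CCCc1oc(CCCCCCCCCCO)c(C)c1C | intermediate
13 | 2-(10-bromodecyl)-3,4-dimethyl-5-propylfuran | CCCc1oc(CCCCCCCCCCBr)c(C)c1C | intermediate
14 | methyl (2S)-2-acetamido-3-hydroxypropanoate (N-acetyl-L-serine methyl ester) | CC(=O)N[C@@H](CO)C(=O)OC | starting material
15 | methyl (2S)-2-acetamido-3-[(tert-butyldimethylsilyl)oxy]propanoate | CC(=O)N[C@@H](CO[Si](C)(C)C(C)(C)C)C(=O)OC | intermediate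
16 | (2S)-2-acetamido-3-[(tert-butyldimethylsilyl)oxy]-N-methoxy-N-methylpropanamide | CC(=O)N[C@@H](CO[Si](C)(C)C(C)(C)C)C(=O)N(C)OC | intermediate
17 | [10-(3,4-dimethyl-5-propylfuran-2-yl)decyl]magnesium bromide | CCCc1oc(CCCCCCCCCC[Mg]Br)c(C)c1C | intermediate
18 | N-[(2S)-1-[(tert-butyldimethylsilyl)oxy]-13-(3,4-dimethyl-5-propylfuran-2-yl)-3-oxotridecan-2-yl]acetamide | CCCc1oc(CCCCCCCCCCC(=O)[C@H](CO[Si](C)(C)C(C)(C)C)NC(C)=O)c(C)c1C | intermediate
19 | N-[(2S)-13-(3,4-dimethyl-5-propylfuran-2-yl)-1-hydroxy-3-oxotridecan-2-yl]acetamide | CCCc1oc(CCCCCCCCCCC(=O)[C@H](CO)NC(C)=O)c(C)c1C | target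

**Step count**
Total steps: 10. Longest linear sequence: 8 (steps 1, 2, 3, 4, 5, 6, 9, 10); steps 7 and 8 form the serine branch.

**Steps most likely to fail**

1. Step 3 (key olefination). Closure to a tetrasubstituted alkene from a ketone and an α-methyl phosphonate may be slow, so base-mediated acyl migration, ketol isomerisation or elimination of the acyloxy group could overtake it. The fallback keeps the same C3–C4 bond but generates the ester enolate reductively instead of by deprotonation. It sets out from 5 and returns at 8. Acylation of 5 with 2-bromopropanoyl bromide and pyridine in CH2Cl2 should give 2-oxotridec-12-en-3-yl 2-bromopropanoate F1. Intramolecular Reformatsky cyclisation with SmI2 in THF at −78 °C should then give 5-(dec-9-en-1-yl)-4-hydroxy-3,4-dimethyloxolan-2-one F2. Dehydration with SOCl2 and pyridine, followed by DBU to bring any non-conjugated alkene isomer into conjugation, should deliver 8.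

2. Step 4 (propyl addition and aromatisation). The organometallic may deprotonate C5 of the butenolide instead of adding, or may add a second time to the ring-opened hydroxy enone. The fallback installs the propyl group as an electrophile on a preformed furan. It sets out from 8 and returns at 10. Reduction of 8 with i-Bu2AlH in CH2Cl2 at −78 °C should give 5-(dec-9-en-1-yl)-3,4-dimethyl-2,5-dihydrofuran-2-ol F3. Acidic work-up should dehydrate it to 2-(dec-9-en-1-yl)-3,4-dimethylfuran F4. Lithiation of the one free α-position with n-BuLi in THF at 0 °C should give [5-(dec-9-en-1-yl)-3,4-dimethylfuran-2-yl]lithium F5, which is alkylated with 1-iodopropane to give 10.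

3. Step 9 (fragment coupling). Wurtz homocoupling may occur during Grignard formation, the amide N–H may quench the reagent, and base-induced elimination of silanolate or enolisation may erode the stereocentre. The fallback replaces the basic Grignard reagent by a neutral palladium-catalysed acylation (Fukuyama ketone synthesis). It sets out from 13 and 15 and returns at 18. Finkelstein exchange of 13 with NaI in acetone should give 2-(10-iododecyl)-3,4-dimethyl-5-propylfuran F6. Insertion of activated Zn dust in THF should give [10-(3,4-dimethyl-5-propylfuran-2-yl)decyl]zinc iodide F7. In parallel, 15 is converted with EtSH and AlMe3 in CH2Cl2 into S-ethyl (2S)-2-acetamido-3-[(tert-butyldimethylsilyl)oxy]propanethioate F8. Coupling of F7 with F8 under PdCl2(PPh3)2 catalysis in toluene/THF at rt should give 18 without epimerisation.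

**Further compounds**
F1 | step 3 | 2-oxotridec-12-en-3-yl 2-bromopropanoate (mixture of stereoisomers) | C=CCCCCCCCCC(OC(=O)C(C)Br)C(C)=O
F2 | step 3 | 5-(dec-9-en-1-yl)-4-hydroxy-3,4-dimethyloxolan-2-one (mixture of stereoisomers) | C=CCCCCCCCCC1OC(=O)C(C)C1(C)O
F3 | step 4 | 5-(dec-9-en-1-yl)-3,4-dimethyl-2,5-dihydrofuran-2-ol (mixture of stereoisomers) | C=CCCCCCCCCC1OC(O)C(C)=C1C
F4 | step 4 | 2-(dec-9-en-1-yl)-3,4-dimethylfuran | C=CCCCCCCCCc1occ(C)c1C
F5 | step 4 | [5-(dec-9-en-1-yl)-3,4-dimethylfuran-2-yl]lithium | C=CCCCCCCCCc1oc([Li])c(C)c1C
F6 | step 9 | 2-(10-iododecyl)-3,4-dimethyl-5-propylfuran | CCCc1oc(CCCCCCCCCCI)c(C)c1C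
F7 | step 9 | [10-(3,4-dimethyl-5-propylfuran-2-yl)decyl]zinc iodide | CCCc1oc(CCCCCCCCCC[Zn]I)c(C)c1C
F8 | step 9 | S-ethyl (2S)-2-acetamido-3-[(tert-butyldimethylsilyl)oxy]propanethioate | CCSC(=O)[C@H](CO[Si](C)(C)C(C)(C)C)NC(C)=O
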